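## The problem

Robinetinidol-(4α→8)-gallocatechin (16) consists of two 2-arylchroman-3-ol units joined by one bond, from the sp3 carbon C4 of the upper ring C to the aromatic carbon C8 of the lower ring D. It has five stereocentres. Lower C2 and C3 (2R,3S) are those of natural (+)-gallocatechin (8) and can be bought. Upper C2, C3 and C4 (2R,3S,4S) are 2,3-trans-3,4-trans: the C2 aryl (ring B) and the C4 aryl (ring D) are cis, and the C3 hydroxyl is trans to both. Within ring C one centre can govern the other two, because a syn addition of H and O across a C3=C4 double bond, on the face away from the C2 aryl, gives exactly this pattern. Ring A is a resorcinol-type ring with no oxygen at C5, so the classical cation union of a flavan-3,4-diol with a flavan-3-ol is sluggish and tends to give 4α/4β and 4→8/4→6 mixtures. The position on ring D and the configuration at C4 are therefore the two things a synthesis must fix. Nine phenols, six of them in two pyrogallol rings, oxidise readily in air and base, free-phenol flavans epimerise at C2 in base, and the interflavan bond and the benzylic C2–O bonds are acid-labile, so every phenol must stay masked until a final neutral step. The enabling feature is that upper C4 bears no heteroatom and is bonded to two arenes, C4a of ring A and C8 of ring D. It can therefore be carried as an alkyne carbon already attached to C8 of gallocatechin, and the C4–C4a bond can be made by attack of ring A, whose carbon para to O7 and ortho to O1 is its doubly activated site.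

## Retrosynthesis

**16 from 15.** The ten O–CH2Ph bonds of 15 are cut (nine phenols and the lower 3-OH). Benzyl ethers tolerate every reagent class on the route (Grignard reagent, NaH, Pd/Cu, cationic gold, borane, alkaline peroxide) and all fall in one neutral hydrogenolysis, the mildest way to release two pyrogallol rings. The forward step must spare the doubly benzylic C4–C8 bond and the two benzylic C2–O1 bonds.

**15 from 13.** The C3–O and C4–H bonds of ring C are cut, leading back to the 4-arylflav-3-ene 13. The neighbouring cut, C4–C8 by cation chemistry, would reopen the 4→8/4→6 and 4α/4β questions. Here the ring D attachment is already fixed and a single syn hydroboration–oxidation sets C3 and C4 together under control of C2. The precursor has two fewer stereocentres. The forward step needs boron at C3 and attack anti to the C2 aryl.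

**13 from 12.** The C4–C4a bond is cut, opening ring C to the aryl propargyl ether 12. C4 becomes an alkyne carbon and ring A a simple 3-benzyloxyphenyl ether on C2. Cutting O1–C2 instead would require a stereoselective C–O closure onto a benzylic carbon. The chosen cut leaves C2 as a pre-formed, untouched stereocentre and makes the closure a redox-neutral isomerisation. The forward reaction must close 6-endo, attack para to the benzyloxy group, and leave the ionisable C2–O bond intact.

**12 from 7 and 11.** The C(sp)–C8 bond is cut, a Sonogashira disconnection, into the terminal alkyne 7 and the 8-iodide 11. This is the convergent point: one half carries the catalytically set stereocentre and the other the two purchased ones. Any minor enantiomer of 7 becomes a diastereomer of 12 and can be removed there.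

**11 from 10, 9 and 8.** The C8–I bond is cut, then the O-benzyl bonds. Electrophilic halogenation of per-benzylated 5,7-dioxygenated flavans goes to C8, so the regiochemistry of the interflavan bond is settled at this step. Benzylation is done in two stages (K2CO3 for the phenols to give 9, NaH for the 3-OH to give 10) so that strong base never meets a free-phenol flavan.

**7 from 5 and 6; 5 from 4; 4 from 2 and 3; 2 from 1.** The propargylic C–O bond is cut to 3-(benzyloxy)phenol (6) and the racemic propargylic carbonate 5. A copper–pybox propargylic substitution sets this one stereocentre enantioselectively from racemic material, which a resolution or a reduction/inversion sequence would only do in more steps. The carbonate 5 comes from alcohol 4, made from aldehyde 2 and ethynylmagnesium bromide (3). The alkyne must be terminal for the copper step, so no silyl group is used. Aldehyde 2 is the tribenzyl ether of 3,4,5-trihydroxybenzaldehyde (1).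

## Roads not taken

**Alternative 1:** Both C3–O bonds and both C2–H bonds are cut, leading to a bis(flav-2-ene) A1 whose only stereocentre is upper C4. In the forward step monoisopinocampheylborane would add to both enol-ether double bonds with boron at C3, and oxidation would give the diol A2. Its merit is real: four stereocentres in one operation and only a hydrogenolysis afterwards, which is better than the chosen plan in stereocentres per step. Its weak points are specific to this target. The lower ring of A1 has no resident stereocentre, so the reagent alone must set lower C2 and C3. In the upper ring the same reagent must agree with the bias from the crowded C4, and a bulky borane has to reach C3 next to a diaryl-substituted carbon. Each C3 borane is β to the ring oxygen and can eliminate with ring opening. The route also discards the two stereocentres that gallocatechin supplies, and it needs a separate enantioselective construction of upper C4 in A1. The chosen plan sets fewer centres per step, but each centre has a single, independent control element.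

**Alternative 2:** The lower ring F is cut at O1–C2 and C3–C4, leading to a ring D salicylaldehyde A3 that already carries the complete upper unit, and to the cinnamaldehyde A4. In the forward step a diarylprolinol silyl ether would promote an oxa-Michael addition and aldol condensation to give the 2-aryl-2H-chromene-3-carbaldehyde A5. The step is metal-free, catalytic in a cheap amine and simple to run, and in those respects it is better than a gold-catalysed step. For this target it rebuilds the one ring that is available enantiopure. The phenol that must add is flanked by the bulky flavan-4-yl group. C2 of A5 can racemise by retro-oxa-Michael reaction. After the key step the formyl carbon must be excised, a hydroxyl installed trans to the C2 aryl and C4 reduced, which takes several steps and has no stereochemical guarantee. The hard problems (upper C4 and the C4–C8 bond) are only moved upstream into A3. The chosen plan ends two steps after its key step.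

**Alternative 3:** Ring C is cut at O1–C2 and C3–C4. A chiral phosphoric acid would dehydrate the benzhydrol A6 to the ring A ortho-quinone methide A7, which would add the (E)-styrylboronate A8 to give the C3 boronate A9. This is the most convergent of the four plans: two bonds and three stereocentres at once, gallocatechin kept intact, and a C–B bond that maps onto C3–OH with retention. In bond and stereocentre economy it beats the chosen plan. Against it, ortho-quinone methides react best with electron-rich alkenes and an alkenylboronate is not one. The methide carbon of A7 carries a doubly ortho-substituted, chiral aryl group that hinders the reacting terminus and competes with the catalyst for facial control. The required 3,4-trans outcome depends on one particular endo/exo mode. The step would have to be developed, whereas the chosen plan uses only reaction types established on its substrate classes, and it fixes the upper C2 separately from C3 and C4.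

Key step: step 9

## Route

Remark on the chemistry: the Ph-pybox antipode for step 4 is the one that gives (S)-7 (both antipodes are commercial). The descriptor of the carbon that becomes upper C2 changes along 7 (S), 12 (R), 13 (2S) and 15 (2R) only because the CIP rank of its carbon neighbours changes; its spatial arrangement is never altered.

Step 1
Reactants: 1 3,4,5-trihydroxybenzaldehyde
Product: 2 3,4,5-tris(benzyloxy)benzaldehyde
Conditions: BnBr, K2CO3, DMF, 60 °C
Reagents that add atoms: benzyl bromide, BrCc1ccccc1
Why: Williamson etherification of three acidic phenols with a mild base; the aldehyde is untouched and the product is a known, crystalline compound.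

Step 2
Reactants: 2 3,4,5-tris(benzyloxy)benzaldehyde, 3 ethynylmagnesium bromide
Product: 4 rac-1-[3,4,5-tris(benzyloxy)phenyl]prop-2-yn-1-ol
Conditions: THF, 0 °C to rt; then sat. aq. NH4Cl
Reagents that add atoms: none
Why: Grignard addition of an acetylide to a non-enolisable aryl aldehyde; a racemate is wanted because the stereocentre is set in step 4.

Step 3
Reactants: 4 rac-1-[3,4,5-tris(benzyloxy)phenyl]prop-2-yn-1-ol
Product: 5 rac-tert-butyl 1-[3,4,5-tris(benzyloxy)phenyl]prop-2-yn-1-yl carbonate
Conditions: Boc2O, DMAP (cat.), CH2Cl2, 0 °C to rt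
Reagents that add atoms: di-tert-butyl dicarbonate, CC(C)(C)OC(=O)OC(=O)OC(C)(C)C
Why: DMAP-catalysed carbonate formation on a secondary alcohol; the carbonate is the leaving group for step 4 and releases its own base (tert-butoxide) on ionisation.

Step 4
Reactants: 5 rac-tert-butyl 1-[3,4,5-tris(benzyloxy)phenyl]prop-2-yn-1-yl carbonate, 6 3-(benzyloxy)phenol
Product: 7 (S)-1-(benzyloxy)-3-({1-[3,4,5-tris(benzyloxy)phenyl]prop-2-yn-1-yl}oxy)benzene
Conditions: (CuOTf)2·C6H6 (5 mol%), Ph-pybox (antipode giving (S)-7, 11 mol%), iPr2NEt, CH2Cl2, −20 °C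
Reagents that add atoms: none
Why: Copper-catalysed asymmetric propargylic etherification: the monovalent copper acetylide of the terminal alkyne loses carbonate to give a copper allenylidene, and the phenol adds to its γ-carbon on the face left open by the pybox ligand, so both enantiomers of 5 converge on one enantiomer of 7; 1-arylpropargyl esters with phenols are the established substrate class, and the 3,4,5-trialkoxyphenyl group is electronically close to phenyl.

Step 5
Reactants: 8 (+)-gallocatechin
Product: 9 5,7,3',4',5'-penta-O-benzyl-(+)-gallocatechin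
Conditions: BnBr, K2CO3, DMF, 0 °C to rt, Ar
Reagents that add atoms: benzyl bromide, BrCc1ccccc1
Why: Williamson etherification of the five phenols only; carbonate does not deprotonate the 3-OH, and low temperature under argon limits oxidation of the pyrogallol ring and base-induced epimerisation at C2.

Step 6
Reactants: 9 5,7,3',4',5'-penta-O-benzyl-(+)-gallocatechin
Product: 10 3,5,7,3',4',5'-hexa-O-benzyl-(+)-gallocatechin
Conditions: NaH, BnBr, Bu4NI (cat.), DMF, 0 °C to rt
Reagents that add atoms: benzyl bromide, BrCc1ccccc1
Why: Williamson etherification of the secondary alcohol; with all phenols capped the flavan cannot open to a quinone methide, so C2 and C3 are stable to NaH.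

Step 7
Reactants: 10 3,5,7,3',4',5'-hexa-O-benzyl-(+)-gallocatechin
Product: 11 8-iodo-3,5,7,3',4',5'-hexa-O-benzyl-(+)-gallocatechin
Conditions: NIS, CH2Cl2, 0 °C, dark
Reagents that add atoms: N-iodosuccinimide, O=C1CCC(=O)N1I
Why: Electrophilic aromatic iodination of the phloroglucinol-type ring D; per-benzylated 5,7-dioxygenated flavans are halogenated at C8 in preference to C6, and one equivalent of reagent avoids the 6,8-dihalide.

Step 8
Reactants: 7 (S)-1-(benzyloxy)-3-({1-[3,4,5-tris(benzyloxy)phenyl]prop-2-yn-1-yl}oxy)benzene, 11 8-iodo-3,5,7,3',4',5'-hexa-O-benzyl-(+)-gallocatechin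
Product: 12 (R)-3-benzyloxyphenyl 1-[3,4,5-tris(benzyloxy)phenyl]-3-(3,5,7,3',4',5'-hexa-O-benzylgallocatechin-8-yl)prop-2-ynyl ether
Conditions: Pd(PPh3)2Cl2 (5 mol%), CuI (10 mol%), Et3N/THF, 50 °C, degassed
Reagents that add atoms: none
Why: Sonogashira coupling of a terminal alkyne with an aryl iodide; 2,6-dialkoxyaryl iodides couple under these conditions, the basic medium leaves the propargylic ether alone, and any minor enantiomer of 7 gives a diastereomer of 12 that can be removed by chromatography.

Step 9
Reactants: 12 (R)-3-benzyloxyphenyl 1-[3,4,5-tris(benzyloxy)phenyl]-3-(3,5,7,3',4',5'-hexa-O-benzylgallocatechin-8-yl)prop-2-ynyl ether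
Product: 13 (2S)-7-benzyloxy-2-[3,4,5-tris(benzyloxy)phenyl]-4-(3,5,7,3',4',5'-hexa-O-benzylgallocatechin-8-yl)-2H-chromene
Conditions: (Ph3P)AuNTf2 (5 mol%), CH2Cl2, 0 °C to rt, dark
Reagents that add atoms: none
Why: Cationic monovalent gold binds the alkyne and slips towards C3, so positive charge builds on C4 where the trialkoxyphenyl ring D stabilises it; the ring A carbon para to the benzyloxy group attacks C4 anti to gold in a Friedel–Crafts sense, and rearomatisation with protodeauration of the C3 vinylgold gives the chromene and returns the catalyst. The closest known reaction type is the gold- or platinum-catalysed intramolecular hydroarylation of aryl propargyl ethers to 2H-chromenes, which includes 3-arylpropargyl ethers giving 4-aryl-2H-chromenes. Ring C is closed 6-endo-dig by forming C4–C4a. No stereocentre is created; C2 takes no part in any bond change and keeps its arrangement. 6-endo over 5-exo closure is secured by the alkyne polarisation, since the carbon bearing ring D is the electrophilic one and it is the distal carbon of the tether. Attack para rather than ortho to the benzyloxy group is secured by sterics: the ortho site lies between two oxygens and would place a 5-benzyloxy group peri to the doubly ortho-substituted ring D. The ether oxygens of ring D can reach only C3, the electronically mismatched carbon, and benzyl transfer from such oxonium ions needs heat. Low temperature, the absence of added acid and exclusion of light guard against ionisation of the C2–O bond in 12 and against electrocyclic ring opening of 13.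

Step 10
Reactants: 13 (2S)-7-benzyloxy-2-[3,4,5-tris(benzyloxy)phenyl]-4-(3,5,7,3',4',5'-hexa-O-benzylgallocatechin-8-yl)-2H-chromene
Product: 15 7,3',4',5'-tetra-O-benzylrobinetinidol-(4α→8)-3,5,7,3',4',5'-hexa-O-benzylgallocatechin (upper unit 2R,3S,4S; upper 3-OH free), via upper-C3 alkylborane 14 (not isolated)
Conditions: BH3·THF, THF, 0 °C to rt; then aq. NaOH, H2O2, 0 °C
Reagents that add atoms: hydrogen peroxide, OO; borane–tetrahydrofuran, [BH3-][O+]1CCCC1 (boron only in 14)
Why: Hydroboration–oxidation of a flav-3-ene: boron goes to C3, away from the diaryl-substituted C4, on the face anti to the C2 aryl; syn delivery of H to C4 on that face puts ring D cis to the C2 aryl, and oxidation with retention gives the 2,3-trans-3,4-trans alcohol, so C2 controls both new centres.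

Step 11
Reactants: 15 7,3',4',5'-tetra-O-benzylrobinetinidol-(4α→8)-3,5,7,3',4',5'-hexa-O-benzylgallocatechin
Product: 16 robinetinidol-(4α→8)-gallocatechin
Conditions: H2 (1 atm), Pd(OH)2/C, THF/MeOH, rt
Reagents that add atoms: none
Why: Catalytic hydrogenolysis of ten benzyl ethers under neutral conditions, as in established procyanidin deprotections; the C4–C8 bond and the cyclic C2–O1 ethers are expected to survive, and the product should be filtered under argon and freeze-dried to avoid oxidation.

## Compound list

1 | 3,4,5-trihydroxybenzaldehyde | O=Cc1cc(O)c(O)c(O)c1 | starting material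
2 | 3,4,5-tris(benzyloxy)benzaldehyde | O=Cc1cc(OCc2ccccc2)c(OCc2ccccc2)c(OCc2ccccc2)c1 | intermediate
3 | ethynylmagnesium bromide | C#C[Mg]Br | starting material
4 | rac-1-[3,4,5-tris(benzyloxy)phenyl]prop-2-yn-1-ol | C#CC(O)c1cc(OCc2ccccc2)c(OCc2ccccc2)c(OCc2ccccc2)c1 | intermediate
5 | rac-tert-butyl 1-[3,4,5-tris(benzyloxy)phenyl]prop-2-yn-1-yl carbonate | C#CC(OC(=O)OC(C)(C)C)c1cc(OCc2ccccc2)c(OCc2ccccc2)c(OCc2ccccc2)c1 | intermediate
6 | 3-(benzyloxy)phenol | Oc1cccc(OCc2ccccc2)c1 | starting material
7 | (S)-1-(benzyloxy)-3-({1-[3,4,5-tris(benzyloxy)phenyl]prop-2-yn-1-yl}oxy)benzene | c1ccccc1COc1cccc(c1)O[C@H](c1cc(OCc3ccccc3)c(OCc3ccccc3)c(OCc3ccccc3)c1)C#C | intermediate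
8 | (+)-gallocatechin, (2R,3S) | Oc1cc(O)c2c(c1)O[C@H](c1cc(O)c(O)c(O)c1)[C@@H](O)C2 | starting material
9 | 5,7,3',4',5'-penta-O-benzyl-(+)-gallocatechin | c1ccccc1COc1cc(OCc3ccccc3)c2c(c1)O[C@H](c1cc(OCc3ccccc3)c(OCc3ccccc3)c(OCc3ccccc3)c1)[C@@H](O)C2 | intermediate
10 | 3,5,7,3',4',5'-hexa-O-benzyl-(+)-gallocatechin | c1ccccc1COc1cc(OCc3ccccc3)c2c(c1)O[C@H](c1cc(OCc3ccccc3)c(OCc3ccccc3)c(OCc3ccccc3)c1)[C@@H](OCc1ccccc1)C2 | intermediate
11 | 8-iodo-3,5,7,3',4',5'-hexa-O-benzyl-(+)-gallocatechin | Ic1c(OCc3ccccc3)cc(OCc3ccccc3)c2c1O[C@H](c1cc(OCc3ccccc3)c(OCc3ccccc3)c(OCc3ccccc3)c1)[C@@H](OCc1ccccc1)C2 | intermediate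
12 | (R)-3-benzyloxyphenyl 1-[3,4,5-tris(benzyloxy)phenyl]-3-(hexa-O-benzylgallocatechin-8-yl)prop-2-ynyl ether | c1ccccc1COc1cccc(c1)O[C@H](c1cc(OCc3ccccc3)c(OCc3ccccc3)c(OCc3ccccc3)c1)C#Cc1c(OCc3ccccc3)cc(OCc3ccccc3)c2c1O[C@H](c1cc(OCc3ccccc3)c(OCc3ccccc3)c(OCc3ccccc3)c1)[C@@H](OCc1ccccc1)C2 | intermediate
13 | (2S)-7-benzyloxy-2-[3,4,5-tris(benzyloxy)phenyl]-4-(hexa-O-benzylgallocatechin-8-yl)-2H-chromene | c1ccccc1COc1ccc2c(c1)O[C@H](c1cc(OCc3ccccc3)c(OCc3ccccc3)c(OCc3ccccc3)c1)C=C2c1c(OCc3ccccc3)cc(OCc3ccccc3)c2c1O[C@H](c1cc(OCc3ccccc3)c(OCc3ccccc3)c(OCc3ccccc3)c1)[C@@H](OCc1ccccc1)C2 | intermediate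
14 | upper-C3 alkylborane (BH2 at C3 trans to the C2 aryl, H at C4 cis to it) | c1ccccc1COc1ccc2c(c1)O[C@H](c1cc(OCc3ccccc3)c(OCc3ccccc3)c(OCc3ccccc3)c1)[C@@H](B)[C@@H]2c1c(OCc3ccccc3)cc(OCc3ccccc3)c2c1O[C@H](c1cc(OCc3ccccc3)c(OCc3ccccc3)c(OCc3ccccc3)c1)[C@@H](OCc1ccccc1)C2 | intermediate (not isolated)
15 | 7,3',4',5'-tetra-O-benzylrobinetinidol-(4α→8)-3,5,7,3',4',5'-hexa-O-benzylgallocatechin | c1ccccc1COc1ccc2c(c1)O[C@H](c1cc(OCc3ccccc3)c(OCc3ccccc3)c(OCc3ccccc3)c1)[C@@H](O)[C@@H]2c1c(OCc3ccccc3)cc(OCc3ccccc3)c2c1O[C@H](c1cc(OCc3ccccc3)c(OCc3ccccc3)c(OCc3ccccc3)c1)[C@@H](OCc1ccccc1)C2 | intermediate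
16 | robinetinidol-(4α→8)-gallocatechin | Oc1ccc2c(c1)O[C@H](c1cc(O)c(O)c(O)c1)[C@@H](O)[C@@H]2c1c(O)cc(O)c2c1O[C@H](c1cc(O)c(O)c(O)c1)[C@@H](O)C2 | target

## Step count and risks

Total: 11 steps. Longest linear sequence: 8 steps (1 → 2 → 4 → 5 → 7 → 12 → 13 → 15 → 16; steps 1–4 and 8–11). The gallocatechin branch (steps 5–7) joins at step 8.

**Step 9 (key step).** The most likely failure is ionisation of the C2–O bond of 12 by the Lewis-acidic gold or by traces of HNTf2. The resulting cation would be benzylic and conjugated through the alkyne to the trialkoxyphenyl ring D, so configuration could be lost or the phenol expelled. The crowded alkyne may also react slowly. Fallback, from 12 back to 13: electrophilic iodocyclisation under buffered, non-acidic conditions (I2, NaHCO3, MeCN, 0 °C to rt) closes the same C4–C4a bond 6-endo and gives the 3-iodo analogue of 13 F1. Radical hydrodeiodination (Bu3SnH, Et3B, air, toluene, rt) then gives 13. Any adventitious aryl iodide on ring D would be reduced in the same operation.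

**Step 4.** Enantioselectivity may erode with the bulky 3,4,5-tris(benzyloxy)phenyl group, and the electron-rich phenol 6 may react at carbon instead of oxygen. Fallback, from 2 back to 7: catalytic asymmetric alkynylation of 2 with ethynyltrimethylsilane (Me2Zn, ProPhenol ligand, toluene) gives (S)-3-(trimethylsilyl)-1-[3,4,5-tris(benzyloxy)phenyl]prop-2-yn-1-ol F2. Mitsunobu etherification with 6 (PPh3, DIAD, toluene, 0 °C) proceeds with inversion to the silylated (R)-aryl ether F3. K2CO3 in MeOH removes the silyl group to give 7.

**Step 8.** Oxidative addition into the electron-rich, doubly ortho-substituted iodide 11 may be slow, so that copper-mediated oxidative dimerisation of 7 consumes the alkyne; prolonged heating of the copper acetylide could also erode the propargylic centre. Fallback, from 7 and 11 back to 12, with the roles reversed in a Negishi coupling: 7 is brominated (NBS, AgNO3 cat., acetone) to the 3-bromoprop-2-ynyl ether F4. Iodine–lithium exchange on 11 (n-BuLi, THF, −78 °C) gives 8-lithio-hexa-O-benzylgallocatechin F5, and ZnCl2 converts it into the 8-(chlorozincio) derivative F6. Coupling of F6 with F4 (Pd(PPh3)4, THF, rt) gives 12; oxidative addition now occurs at the reactive alkynyl bromide.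

**Step 10.** Facial selectivity may be poor if ring D, twisted out of plane at C4, shields both faces. The C3 borane 14 is also β to the ring oxygen through C2 and could eliminate with ring opening on warming. Fallback, from 7 back to 15, replacing steps 8–10 by cation chemistry: gold-catalysed cyclisation of the terminal alkyne 7 ((Ph3P)AuNTf2, CH2Cl2, rt) gives (2S)-7-benzyloxy-2-[3,4,5-tris(benzyloxy)phenyl]-2H-chromene F7. Dihydroxylation anti to the C2 aryl (OsO4 cat., NMO, acetone/H2O) gives the (2R,3S,4S)-2,3-trans-3,4-cis-flavan-3,4-diol F8. Ionisation of its benzylic C4 hydroxyl (BF3·OEt2, CH2Cl2, −40 °C) in the presence of excess 10 lets C8 of 10 attack the cation anti to the C3 hydroxyl and gives 15. This path gives up the guaranteed 4→8 regiochemistry and would need separation from 4β and 4→6 isomers.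

## Further compounds

F1 | step 9 | 7-benzyloxy-3-iodo-2-[3,4,5-tris(benzyloxy)phenyl]-4-(hexa-O-benzylgallocatechin-8-yl)-2H-chromene (C2 arranged as in 13) | c1ccccc1COc1ccc2c(c1)O[C@H](c1cc(OCc3ccccc3)c(OCc3ccccc3)c(OCc3ccccc3)c1)C(I)=C2c1c(OCc3ccccc3)cc(OCc3ccccc3)c2c1O[C@H](c1cc(OCc3ccccc3)c(OCc3ccccc3)c(OCc3ccccc3)c1)[C@@H](OCc1ccccc1)C2
F2 | step 4 | (S)-3-(trimethylsilyl)-1-[3,4,5-tris(benzyloxy)phenyl]prop-2-yn-1-ol | O[C@@H](c1cc(OCc2ccccc2)c(OCc2ccccc2)c(OCc2ccccc2)c1)C#C[Si](C)(C)C
F3 | step 4 | (R)-1-(benzyloxy)-3-({3-(trimethylsilyl)-1-[3,4,5-tris(benzyloxy)phenyl]prop-2-yn-1-yl}oxy)benzene | c1ccccc1COc1cccc(c1)O[C@H](c1cc(OCc3ccccc3)c(OCc3ccccc3)c(OCc3ccccc3)c1)C#C[Si](C)(C)C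
F4 | step 8 | (R)-1-(benzyloxy)-3-({3-bromo-1-[3,4,5-tris(benzyloxy)phenyl]prop-2-yn-1-yl}oxy)benzene | c1ccccc1COc1cccc(c1)O[C@H](c1cc(OCc3ccccc3)c(OCc3ccccc3)c(OCc3ccccc3)c1)C#CBr
F5 | step 8 | 8-lithio-3,5,7,3',4',5'-hexa-O-benzyl-(+)-gallocatechin | [Li]c1c(OCc3ccccc3)cc(OCc3ccccc3)c2c1O[C@H](c1cc(OCc3ccccc3)c(OCc3ccccc3)c(OCc3ccccc3)c1)[C@@H](OCc1ccccc1)C2
F6 | step 8 | 8-(chlorozincio)-3,5,7,3',4',5'-hexa-O-benzyl-(+)-gallocatechin | Cl[Zn]c1c(OCc3ccccc3)cc(OCc3ccccc3)c2c1O[C@H](c1cc(OCc3ccccc3)c(OCc3ccccc3)c(OCc3ccccc3)c1)[C@@H](OCc1ccccc1)C2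
F7 | step 10 | (2S)-7-benzyloxy-2-[3,4,5-tris(benzyloxy)phenyl]-2H-chromene | c1ccccc1COc1ccc2c(c1)O[C@H](c1cc(OCc3ccccc3)c(OCc3ccccc3)c(OCc3ccccc3)c1)C=C2
F8 | step 10 | (2R,3S,4S)-7-benzyloxy-2-[3,4,5-tris(benzyloxy)phenyl]chromane-3,4-diol (2,3-trans-3,4-cis) | c1ccccc1COc1ccc2c(c1)O[C@H](c1cc(OCc3ccccc3)c(OCc3ccccc3)c(OCc3ccccc3)c1)[C@@H](O)[C@H]2O
A1 | alternative 1 | benzyl-protected bis(flav-2-ene) with upper C4 as in the target | c1ccccc1COc1ccc2c(c1)OC(c1cc(OCc3ccccc3)c(OCc3ccccc3)c(OCc3ccccc3)c1)=C[C@@H]2c1c(OCc3ccccc3)cc(OCc3ccccc3)c2c1OC(c1cc(OCc3ccccc3)c(OCc3ccccc3)c(OCc3ccccc3)c1)=CC2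
A2 | alternative 1 | nona-O-benzyl target with both 3-hydroxyls free | c1ccccc1COc1ccc2c(c1)O[C@H](c1cc(OCc3ccccc3)c(OCc3ccccc3)c(OCc3ccccc3)c1)[C@@H](O)[C@@H]2c1c(OCc3ccccc3)cc(OCc3ccccc3)c2c1O[C@H](c1cc(OCc3ccccc3)c(OCc3ccccc3)c(OCc3ccccc3)c1)[C@@H](O)C2
A3 | alternative 2 | 4,6-bis(benzyloxy)-2-hydroxy-3-(penta-O-benzylrobinetinidol-4-yl)benzaldehyde | c1ccccc1COc1ccc2c(c1)O[C@H](c1cc(OCc3ccccc3)c(OCc3ccccc3)c(OCc3ccccc3)c1)[C@@H](OCc1ccccc1)[C@@H]2c1c(OCc3ccccc3)cc(OCc3ccccc3)c(C=O)c1O
A4 | alternative 2 | (E)-3,4,5-tris(benzyloxy)cinnamaldehyde | O=C/C=C/c1cc(OCc2ccccc2)c(OCc2ccccc2)c(OCc2ccccc2)c1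
A5 | alternative 2 | benzyl-protected dimer whose lower unit is a 2-aryl-2H-chromene-3-carbaldehyde | c1ccccc1COc1ccc2c(c1)O[C@H](c1cc(OCc3ccccc3)c(OCc3ccccc3)c(OCc3ccccc3)c1)[C@@H](OCc1ccccc1)[C@@H]2c1c(OCc3ccccc3)cc(OCc3ccccc3)c2c1O[C@H](c1cc(OCc3ccccc3)c(OCc3ccccc3)c(OCc3ccccc3)c1)C(C=O)=C2
A6 | alternative 3 | (4-benzyloxy-2-hydroxyphenyl)(hexa-O-benzylgallocatechin-8-yl)methanol | OC(c1ccc(OCc3ccccc3)cc1O)c1c(OCc3ccccc3)cc(OCc3ccccc3)c2c1O[C@H](c1cc(OCc3ccccc3)c(OCc3ccccc3)c(OCc3ccccc3)c1)[C@@H](OCc1ccccc1)C2
A7 | alternative 3 | ring A ortho-quinone methide with the gallocatechin-8-yl group on the methide carbon | O=C1C=C(OCc3ccccc3)C=CC1=Cc1c(OCc3ccccc3)cc(OCc3ccccc3)c2c1O[C@H](c1cc(OCc3ccccc3)c(OCc3ccccc3)c(OCc3ccccc3)c1)[C@@H](OCc1ccccc1)C2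
A8 | alternative 3 | (E)-2-[3,4,5-tris(benzyloxy)styryl]-4,4,5,5-tetramethyl-1,3,2-dioxaborolane | CC1(C)OB(/C=C/c2cc(OCc3ccccc3)c(OCc3ccccc3)c(OCc3ccccc3)c2)OC1(C)C
A9 | alternative 3 | benzyl-protected dimer with a pinacolboryl group at upper C3 | c1ccccc1COc1ccc2c(c1)O[C@H](c1cc(OCc3ccccc3)c(OCc3ccccc3)c(OCc3ccccc3)c1)[C@@H](B1OC(C)(C)C(C)(C)O1)[C@@H]2c1c(OCc3ccccc3)cc(OCc3ccccc3)c2c1O[C@H](c1cc(OCc3ccccc3)c(OCc3ccccc3)c(OCc3ccccc3)c1)[C@@H](OCc1ccccc1)C2
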